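## The problem

Alpinnanin C (30) is an open-chain 1,7-diarylheptanoid (C1 carries the 4-hydroxyphenyl ring, C7 the phenyl ring) whose C3 is bonded directly to C3' of a cardamonin-type chalcone ring A (C1' acyl, C2' and C4' hydroxyl, C6' methoxy). No ring has to be closed: the work lies in joining three carbon groups at C3 and in placing four different substituents on ring A without regiochemical doubt. The two stereocentres, (R)-C3 and (S)-C5, are separated by the C4 methylene on a freely rotating chain, so neither can be trusted to control the other and each needs its own source of asymmetry. C3 is both benzylic to an electron-rich ring and allylic to a 4-oxygenated styrene. Acid can therefore ionise the C1=C2/C3 region, and the C1 cation is captured by a ring-A hydroxyl or by the C5 hydroxyl to give flavan- or tetrahydropyran-type ethers; strong base threatens the C3–H bond. The 2'-hydroxychalcone is a Michael acceptor that closes to a flavanone under acid or base, so it should appear late and the final deprotection has to be mild. On ring A the chain sits on the only carbon flanked by two oxygens of a symmetrical 5-methoxyresorcinol pattern, and the two remaining ring carbons are equivalent until one is acylated. The feature that opens the chosen route is C3 itself: a CH carbon carrying three different carbon groups (ring-A carbon C3', methylene C4, alkenyl carbon C2), which can be a single carbon held on boron that receives these groups one after another by 1,2-shifts.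

## Retrosynthesis

**Protecting groups (30 from 29).** No skeletal bond is cut. All three phenols are carried as methoxymethyl ethers and the C5 hydroxyl as a silyl ether, so one treatment with dilute methanolic acid releases 30 from 29. Methoxymethyl is chosen because the same group directs the early lithiation of ring A; putting it on the styrene phenol as well avoids a separate fluoride step. The forward reaction must be gentle enough for the enone and the 4-hydroxystyrene.

**C1'–carbonyl bond (29 from 25 and 26; 25 from 24).** The cinnamoyl group is cut off at the bond between C1' and the carbonyl carbon. An aldol condensation of a ring-A acetophenone would require a ketone to pass through the organolithium steps, and a Friedel–Crafts acylation needs Lewis acids that the chain would not survive. Aryl iodide 25 and Weinreb amide 26 give the enone in one operation, and 25 comes from 24 by iodination, since the two free ring-A positions of 24 are interconverted by rotation about C3'–C3. The precursor 24 lacks the most fragile group of the target. The forward steps need iodination of ring A in preference to the styrene, and iodine–lithium exchange that outruns deprotonation at C3.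

**C5–C6 bond (24 from 23; 23 from 20 and 22).** The carbinol is cut between C5 and C6, giving aldehyde 20 and bis(2-phenylethyl)zinc 22 (from iodide 21). The neighbouring cut C4–C5 would need a carbanion at C4 next to the C3 stereocentre. Reduction of a C5 ketone would have to distinguish two methylene flanks. Aldehyde 20 has one stereocentre and no oxygen function at C5 to protect. The addition has to be reagent-controlled, because C3 is β to the carbonyl and gives no useful bias.

**C2–C3 bond (20 from 19; 19 from 13 and 15).** After unmasking of the aldehyde (19 to 20), the styrene is cut between C3 and alkenyl carbon C2. A boronate at C3 (13) and alkenyl iodide 15 (from aldehyde 14) are joined by a stereoretentive olefination. A Wittig or Julia reaction would need an epimerisable α-aryl aldehyde at C3, and allylic substitution on an unsymmetrical 1,3-disubstituted allyl system has a regiochemical problem. Boronate 13 contains neither the alkene nor the 4-oxygenated ring. The forward step must keep the configuration at C3 and give the E alkene.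

**C3'–C3 and C3–C4 bonds (13 from 6, 7 and 8).** This is the key disconnection: both bonds to C3 are cut, and C3 itself comes from dichloromethane 7. Asymmetric conjugate addition of a di-ortho-substituted aryl nucleophile, or a Friedel–Crafts alkylation of the phloroglucinol ring, would be the neighbouring options; neither offers comparable control over C3. Aryl boronate 6 has no stereocentre on carbon, and Grignard reagent 8 is commercial. The forward reaction needs a diastereoselective first shift, a stereospecific second shift, and a benzylic chloride intermediate that keeps its configuration long enough.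

**C3'–B bond (6 from 2 and 3; 2 from 1).** The boronate is cut at the aryl–boron bond. Bis(methoxymethyl) ether 2 is lithiated between its two directing groups and borylated, and diol 3 is introduced by transesterification. Compound 2 comes from 5-methoxyresorcinol 1 in one step, so the methyl ether of the target is present from the first compound.

## Roads not taken

**Alternative 1:** The cut is C2–C3 together with a temporary O–C1 bond. Benzylic alcohol A1, which already holds ring A, C3 to C7 and the C5 stereocentre, would be ionised to an ortho-quinone methide whose methide carbon is C3. Styrene A2 would add across it in an inverse-demand [4+2] cycloaddition to give the 2,4-cis flavan A3.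
- Merits: the step is convergent and metal-free. The chain ends up on the correct ring-A carbon because both ortho hydroxyls are equivalent. The pyran ring masks one phenol and so differentiates the two ring-A hydroxyls.
- Weak points: the two faces of the methide are distinguished only by the C5 silyloxy group two atoms away on a flexible chain, so C3 would form with little control unless a chiral acid catalyst took over. A3 must then be reopened by cleaving O–C1 and forming the E C1=C2 alkene. That is the reverse of the cyclisation that endangers the target, and it would have to be done on a compound that still lacks the cinnamoyl group.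
- Comparison: A3 would be reached in fewer operations than 19 and without boron, selenium or chromium reagents; in that respect this road is better. Against this the chosen plan sets a reagent-fixed C3, direct formation of the E alkene in step 5, and no ring to reopen.

**Alternative 2:** The cut lies inside ring A at C1'–C2'. Pyrone A4 would be opened by Mg(OMe)2 to a chelated triketo ester, which closes by Claisen condensation to chalcone A5.
- Merits: ring and acyl group arrive together, so steps 10 and 11 of the chosen route would be unnecessary and no arene substitution is involved. Here this road is clearly better.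
- Weak points: A5 is a 2',4',6'-triol, while the target carries its methyl on O6', one of two chelated ortho hydroxyls; the freer O4' would alkylate first. The C3 stereocentre would have to be attached to the pyrone beforehand with a secondary 1,3-diarylallyl electrophile, with regio- and stereochemical problems of its own. During the cyclisation C3 sits beside an enolisable 1,3-dicarbonyl carbon, which invites epimerisation or retro-allylation. An aldol mode of ring closure competes, and the enone must survive methoxide.
- Comparison: the chosen plan pays with two late steps on ring A, but the methyl ether is in place from compound 1 and C3 is never next to an enolate.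

**Alternative 3:** The cut is C1–C2 with a temporary O–C1 bond. Homoallylic alcohol A6 (C5 already set) would condense with aldehyde A7. The oxocarbenium ion is attacked by the 1,1-disubstituted alkene, and Et3SiH reduces the tertiary benzylic cation at C3, giving the all-cis tetrahydropyran A8.
- Merits: C3 is set from C5 through a chair transition state, so one stereocentre controls the other. This is more economical than the two independent controlled events (steps 3 and 8) of the chosen plan. The pivalate also tames the electron-rich styrene ring until late.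
- Weak points: A8 must be reopened at O–C1 with formation of the E alkene, through a para-quinone methide after loss of the pivalate, against the tendency of the open form to reclose. The benzyl ethers must be removed without touching two alkenes, and the chalcone still has to be installed.
- Comparison: this road is stronger in stereocontrol. The chosen plan sets against it an alkene made directly with defined geometry, no ring-opening equilibrium, and independent choice of configuration at C3 and C5.

Key step: step 3

Remark: the heptanoid chain is numbered C1 (4-hydroxyphenyl end) to C7 and ring A C1' (acyl) to C6' (methoxy); the sense of induction in steps 3 and 8 is assigned from the accepted models for these reagents and, should either prove opposite, the enantiomeric diol or ligand would be used; compounds 1, 3, 7, 8, 14, 21 and 26 are taken as purchased.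

## Route

Step 1
Reactants: 1 5-methoxyresorcinol (5-methoxybenzene-1,3-diol)
Product: 2 1-methoxy-3,5-bis(methoxymethoxy)benzene
Conditions: NaH, DMF, 0 °C; MOMCl, 0 °C → rt
Reagents that add atoms: chloromethyl methyl ether (MOMCl), COCCl
Why: Double Williamson O-alkylation of the bis-phenoxide; the two methoxymethyl ethers later direct lithiation to the carbon between them and are removed together at the end.

Step 2
Reactants: 2 1-methoxy-3,5-bis(methoxymethoxy)benzene; 3 (1R,2R)-1,2-dicyclohexylethane-1,2-diol
Product: 6 (4R,5R)-4,5-dicyclohexyl-2-[4-methoxy-2,6-bis(methoxymethoxy)phenyl]-1,3,2-dioxaborolane, via aryllithium 4 (not isolated), via lithium aryltriisopropoxyborate 5 (not isolated)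
Conditions: n-BuLi, THF, 0 °C; B(OiPr)3, −78 °C → rt; 3, AcOH, rt
Reagents that add atoms: triisopropyl borate, CC(C)OB(OC(C)C)OC(C)C
Why: Directed ortho-metalation at the carbon flanked by two chelating methoxymethoxy groups (methoxy is the weaker director), borylation of 4 to 5, and buffered transesterification with 3, which avoids isolating the protodeboronation-prone free 2,6-dialkoxyarylboronic acid.

Step 3
Reactants: 6 (4R,5R)-4,5-dicyclohexyl-2-[4-methoxy-2,6-bis(methoxymethoxy)phenyl]-1,3,2-dioxaborolane; 7 dichloromethane; 8 (1,3-dioxolan-2-ylmethyl)magnesium bromide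
Product: 13 (4R,5R)-4,5-dicyclohexyl-2-{(1S)-2-(1,3-dioxolan-2-yl)-1-[4-methoxy-2,6-bis(methoxymethoxy)phenyl]ethyl}-1,3,2-dioxaborolane, via (dichloromethyl)lithium 9 (not isolated), via lithium dichloromethylborate 10 (not isolated), via α-chlorobenzyl boronate 11 (not isolated), via bromomagnesium alkylborate 12 (not isolated)
Conditions: 7, n-BuLi, THF, −100 °C; 6, −100 °C; ZnCl2, −100 → 0 °C; 8 (3 equiv), −78 °C → rt
Reagents that add atoms: none
Why: Matteson homologation: carbenoid 9, made from 7 and n-BuLi, adds to the boron of 6 to give borate 10. ZnCl2-assisted loss of one chloride drives the 1,2-shift of ring-A carbon C3' from boron to carbon (bond C3'–C3) and gives chloride 11; the C2-symmetric (R,R)-diol distinguishes the two diastereotopic chlorides, which by the established rule for such diols gives the (S)-chloride. Grignard reagent 8 then forms borate 12, and its methylene group displaces the remaining chloride with inversion (bond C3–C4); this shift is stereospecific, so C3 of 13 is (S), with boron standing where the alkenyl group will enter. The closest known reaction type is the dichloromethyllithium homologation of chiral-diol aryl boronates followed by Grignard substitution. No ring is closed. The step needs high diastereoselection in the first shift and survival of the configuration of 11, which the trioxygenated ring makes prone to ionisation and chloride exchange. To secure this, ZnCl2 binds free chloride, the mixture is kept at or below 0 °C while 11 exists, and 8 is added in excess to the same flask without isolating 11. Position on ring A is fixed by the boron atom, and in 13 the acetal oxygens sit on the carbon γ to boron, so β-elimination of the boronate cannot occur.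

Step 4
Reactants: 14 4-(methoxymethoxy)benzaldehyde
Product: 15 1-[(E)-2-iodoethenyl]-4-(methoxymethoxy)benzene
Conditions: CHI3, CrCl2, THF, 0 °C → rt
Reagents that add atoms: iodoform, IC(I)I
Why: Takai iodo-olefination; the geminal dichromium species from iodoform and CrCl2 adds to the aldehyde and eliminates to the E alkenyl iodide.

Step 5
Reactants: 13 (4R,5R)-4,5-dicyclohexyl-2-{(1S)-2-(1,3-dioxolan-2-yl)-1-[4-methoxy-2,6-bis(methoxymethoxy)phenyl]ethyl}-1,3,2-dioxaborolane; 15 1-[(E)-2-iodoethenyl]-4-(methoxymethoxy)benzene
Product: 19 2-{(2R,3E)-2-[4-methoxy-2,6-bis(methoxymethoxy)phenyl]-4-[4-(methoxymethoxy)phenyl]but-3-en-1-yl}-1,3-dioxolane, via alkenyllithium 16 (not isolated), via lithium alkenylborate 17 (not isolated), via β-selanyl boronate 18 (not isolated)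
Conditions: 15, t-BuLi, Et2O, −78 °C; 13, THF, −78 °C; PhSeCl, −78 °C; mCPBA, −78 → −45 °C
Reagents that add atoms: none
Why: Zweifel-type olefination in its selenium variant: 16 (iodine–lithium exchange with retention of geometry) adds to boron to give 17, PhSeCl induces the 1,2-shift of C3 with retention at C3 and anti addition across the alkene to give 18, and oxidation to the selenoxide brings about syn elimination of boron and selenium, so the E geometry of 16 is kept and the diol 3 is released. The descriptor at C3 changes from (S) to (R) only because the alkenyl group outranks the methylene group.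

Step 6
Reactants: 19 2-{(2R,3E)-2-[4-methoxy-2,6-bis(methoxymethoxy)phenyl]-4-[4-(methoxymethoxy)phenyl]but-3-en-1-yl}-1,3-dioxolane
Product: 20 (3R,4E)-3-[4-methoxy-2,6-bis(methoxymethoxy)phenyl]-5-[4-(methoxymethoxy)phenyl]pent-4-enal
Conditions: PPTS, acetone/H2O, 55 °C
Reagents that add atoms: water, O
Why: Acid-catalysed acetal hydrolysis; a weak pyridinium acid in wet acetone should open the dioxolane of an unhindered aliphatic aldehyde while aryl methoxymethyl ethers, which need stronger acid or an alcohol solvent, stay in place. C3 is β to the new carbonyl and cannot epimerise by enolisation.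

Step 7
Reactants: 21 (2-iodoethyl)benzene
Product: 22 bis(2-phenylethyl)zinc
Conditions: Et2Zn (neat), CuI (cat.), 50 °C; volatiles removed in vacuo
Reagents that add atoms: diethylzinc, CC[Zn]CC
Why: Knochel iodine–zinc exchange, driven by removal of iodoethane and excess Et2Zn; it gives the salt-free dialkylzinc that a highly enantioselective addition requires.

Step 8
Reactants: 20 (3R,4E)-3-[4-methoxy-2,6-bis(methoxymethoxy)phenyl]-5-[4-(methoxymethoxy)phenyl]pent-4-enal; 22 bis(2-phenylethyl)zinc
Product: 23 (3S,5R,6E)-5-[4-methoxy-2,6-bis(methoxymethoxy)phenyl]-7-[4-(methoxymethoxy)phenyl]-1-phenylhept-6-en-3-ol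
Conditions: (1R,2R)-1,2-bis(trifluoromethanesulfonamido)cyclohexane (8 mol %), Ti(OiPr)4, toluene, −20 °C
Reagents that add atoms: none
Why: Catalytic enantioselective dialkylzinc addition to an aldehyde; the complex formed from Ti(OiPr)4 and the (1R,2R)-bis(sulfonamide) delivers the phenethyl group to the Si face, which gives the (S)-carbinol (C5 of the target). Control comes from the catalyst because the C3 stereocentre, β to the carbonyl, exerts little bias.

Step 9
Reactants: 23 (3S,5R,6E)-5-[4-methoxy-2,6-bis(methoxymethoxy)phenyl]-7-[4-(methoxymethoxy)phenyl]-1-phenylhept-6-en-3-ol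
Product: 24 tert-butyl({(3S,5R,6E)-5-[4-methoxy-2,6-bis(methoxymethoxy)phenyl]-7-[4-(methoxymethoxy)phenyl]-1-phenylhept-6-en-3-yl}oxy)dimethylsilane
Conditions: TBSCl, imidazole, DMF, rt
Reagents that add atoms: tert-butyldimethylsilyl chloride, CC(C)(C)[Si](C)(C)Cl
Why: Standard silylation of a secondary alcohol; it keeps the hydroxyl out of the organolithium chemistry of step 11 and is cleaved in the final acid step.

Step 10
Reactants: 24 tert-butyl({(3S,5R,6E)-5-[4-methoxy-2,6-bis(methoxymethoxy)phenyl]-7-[4-(methoxymethoxy)phenyl]-1-phenylhept-6-en-3-yl}oxy)dimethylsilane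
Product: 25 tert-butyl({(3S,5R,6E)-5-[3-iodo-4-methoxy-2,6-bis(methoxymethoxy)phenyl]-7-[4-(methoxymethoxy)phenyl]-1-phenylhept-6-en-3-yl}oxy)dimethylsilane
Conditions: NIS (1.0 equiv), MeCN, 0 °C, dark
Reagents that add atoms: N-iodosuccinimide, O=C1CCC(=O)N1I
Why: Electrophilic aromatic iodination; ring A is a phloroglucinol triether and far more nucleophilic than the hindered styrene or the mono-oxygenated ring, and its two free positions are interconverted by rotation about C3'–C3, so one equivalent of NIS should give a single mono-iodide.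

Step 11
Reactants: 25 tert-butyl({(3S,5R,6E)-5-[3-iodo-4-methoxy-2,6-bis(methoxymethoxy)phenyl]-7-[4-(methoxymethoxy)phenyl]-1-phenylhept-6-en-3-yl}oxy)dimethylsilane; 26 (2E)-N-methoxy-N-methyl-3-phenylprop-2-enamide
Product: 29 (2E)-1-(3-{(1E,3R,5S)-5-[(tert-butyldimethylsilyl)oxy]-1-[4-(methoxymethoxy)phenyl]-7-phenylhept-1-en-3-yl}-6-methoxy-2,4-bis(methoxymethoxy)phenyl)-3-phenylprop-2-en-1-one, via aryllithium 27 (not isolated), via lithium hemiaminal alkoxide 28 (not isolated)
Conditions: n-BuLi, THF, −78 °C; 26, −78 → 0 °C; H2O
Reagents that add atoms: none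
Why: Iodine–lithium exchange at −78 °C is faster than deprotonation at C3 or addition to the styrene; 27 adds 1,2 to the Weinreb amide, and the chelated tetrahedral intermediate 28 releases the enone only on work-up, so over-addition is excluded (Weinreb ketone synthesis).

Step 12
Reactants: 29 (2E)-1-(3-{(1E,3R,5S)-5-[(tert-butyldimethylsilyl)oxy]-1-[4-(methoxymethoxy)phenyl]-7-phenylhept-1-en-3-yl}-6-methoxy-2,4-bis(methoxymethoxy)phenyl)-3-phenylprop-2-en-1-one
Product: 30 alpinnanin C
Conditions: HCl (1.25 M in MeOH), THF, 0 °C → rt
Reagents that add atoms: none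
Why: Acid-catalysed transacetalisation of the three aryl methoxymethyl ethers to dimethoxymethane and methanolysis of the silyl ether; brief exposure to dilute methanolic HCl is the usual way to unmask 2'-hydroxychalcones, and no stereocentre is involved.

## Compound list

1 | 5-methoxyresorcinol (5-methoxybenzene-1,3-diol) | COc1cc(O)cc(O)c1 | starting material
2 | 1-methoxy-3,5-bis(methoxymethoxy)benzene | COCOc1cc(OC)cc(OCOC)c1 | intermediate
3 | (1R,2R)-1,2-dicyclohexylethane-1,2-diol | O[C@H](C1CCCCC1)[C@H](O)C1CCCCC1 | starting material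
4 | [4-methoxy-2,6-bis(methoxymethoxy)phenyl]lithium | [Li]c1c(OCOC)cc(OC)cc1OCOC | intermediate (not isolated)
5 | lithium triisopropoxy[4-methoxy-2,6-bis(methoxymethoxy)phenyl]borate | [Li+].COCOc1cc(OC)cc(OCOC)c1[B-](OC(C)C)(OC(C)C)OC(C)C | intermediate (not isolated)
6 | (4R,5R)-4,5-dicyclohexyl-2-[4-methoxy-2,6-bis(methoxymethoxy)phenyl]-1,3,2-dioxaborolane | COc1cc(OCOC)c(B2O[C@H](C3CCCCC3)[C@@H](C3CCCCC3)O2)c(OCOC)c1 | intermediate
7 | dichloromethane | ClCCl | starting material
8 | (1,3-dioxolan-2-ylmethyl)magnesium bromide | Br[Mg]CC1OCCO1 | starting material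
9 | (dichloromethyl)lithium | [Li]C(Cl)Cl | intermediate (not isolated)
10 | lithium (4R,5R)-4,5-dicyclohexyl-2-(dichloromethyl)-2-[4-methoxy-2,6-bis(methoxymethoxy)phenyl]-1,3,2-dioxaborolan-2-uide | [Li+].COc1cc(OCOC)c([B-]2(C(Cl)Cl)O[C@H](C3CCCCC3)[C@@H](C3CCCCC3)O2)c(OCOC)c1 | intermediate (not isolated)
11 | (4R,5R)-2-{(S)-chloro[4-methoxy-2,6-bis(methoxymethoxy)phenyl]methyl}-4,5-dicyclohexyl-1,3,2-dioxaborolane | COc1cc(OCOC)c([C@@H](Cl)B2O[C@H](C3CCCCC3)[C@@H](C3CCCCC3)O2)c(OCOC)c1 | intermediate (not isolated)
12 | bromomagnesium (4R,5R)-2-{(S)-chloro[4-methoxy-2,6-bis(methoxymethoxy)phenyl]methyl}-4,5-dicyclohexyl-2-(1,3-dioxolan-2-ylmethyl)-1,3,2-dioxaborolan-2-uide | Br[Mg+].COc1cc(OCOC)c([C@@H](Cl)[B-]2(CC3OCCO3)O[C@H](C4CCCCC4)[C@@H](C4CCCCC4)O2)c(OCOC)c1 | intermediate (not isolated)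
13 | (4R,5R)-4,5-dicyclohexyl-2-{(1S)-2-(1,3-dioxolan-2-yl)-1-[4-methoxy-2,6-bis(methoxymethoxy)phenyl]ethyl}-1,3,2-dioxaborolane | COc1cc(OCOC)c([C@@H](B2O[C@H](C3CCCCC3)[C@@H](C3CCCCC3)O2)CC2OCCO2)c(OCOC)c1 | intermediate
14 | 4-(methoxymethoxy)benzaldehyde | COCOc1ccc(C=O)cc1 | starting material
15 | 1-[(E)-2-iodoethenyl]-4-(methoxymethoxy)benzene | COCOc1ccc(/C=C/I)cc1 | intermediate
16 | {(E)-2-[4-(methoxymethoxy)phenyl]ethenyl}lithium | [Li]/C=C/c1ccc(OCOC)cc1 | intermediate (not isolated)
17 | lithium (4R,5R)-4,5-dicyclohexyl-2-{(1S)-2-(1,3-dioxolan-2-yl)-1-[4-methoxy-2,6-bis(methoxymethoxy)phenyl]ethyl}-2-{(E)-2-[4-(methoxymethoxy)phenyl]ethenyl}-1,3,2-dioxaborolan-2-uide | [Li+].COc1cc(OCOC)c([C@@H]([B-]2(/C=C/c3ccc(OCOC)cc3)O[C@H](C4CCCCC4)[C@@H](C4CCCCC4)O2)CC2OCCO2)c(OCOC)c1 | intermediate (not isolated)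
18 | (4R,5R)-4,5-dicyclohexyl-2-{(1R,2S,3R)-4-(1,3-dioxolan-2-yl)-3-[4-methoxy-2,6-bis(methoxymethoxy)phenyl]-1-[4-(methoxymethoxy)phenyl]-1-(phenylselanyl)butan-2-yl}-1,3,2-dioxaborolane; anti adduct, expected together with its (1S,2R,3R) isomer from attack on the other alkene face, both converging on 19 | COc1cc(OCOC)c([C@H](CC2OCCO2)[C@H](B2O[C@H](C3CCCCC3)[C@@H](C3CCCCC3)O2)[C@@H]([Se]c2ccccc2)c2ccc(OCOC)cc2)c(OCOC)c1 | intermediate (not isolated)
19 | 2-{(2R,3E)-2-[4-methoxy-2,6-bis(methoxymethoxy)phenyl]-4-[4-(methoxymethoxy)phenyl]but-3-en-1-yl}-1,3-dioxolane | COc1cc(OCOC)c([C@@H](/C=C/c2ccc(OCOC)cc2)CC2OCCO2)c(OCOC)c1 | intermediate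
20 | (3R,4E)-3-[4-methoxy-2,6-bis(methoxymethoxy)phenyl]-5-[4-(methoxymethoxy)phenyl]pent-4-enal | COc1cc(OCOC)c([C@@H](/C=C/c2ccc(OCOC)cc2)CC=O)c(OCOC)c1 | intermediate
21 | (2-iodoethyl)benzene | ICCc1ccccc1 | starting material
22 | bis(2-phenylethyl)zinc | C(Cc1ccccc1)[Zn]CCc1ccccc1 | intermediate
23 | (3S,5R,6E)-5-[4-methoxy-2,6-bis(methoxymethoxy)phenyl]-7-[4-(methoxymethoxy)phenyl]-1-phenylhept-6-en-3-ol | COc1cc(OCOC)c([C@@H](/C=C/c2ccc(OCOC)cc2)C[C@@H](O)CCc2ccccc2)c(OCOC)c1 | intermediate
24 | tert-butyl({(3S,5R,6E)-5-[4-methoxy-2,6-bis(methoxymethoxy)phenyl]-7-[4-(methoxymethoxy)phenyl]-1-phenylhept-6-en-3-yl}oxy)dimethylsilane | COc1cc(OCOC)c([C@@H](/C=C/c2ccc(OCOC)cc2)C[C@@H](O[Si](C)(C)C(C)(C)C)CCc2ccccc2)c(OCOC)c1 | intermediate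
25 | tert-butyl({(3S,5R,6E)-5-[3-iodo-4-methoxy-2,6-bis(methoxymethoxy)phenyl]-7-[4-(methoxymethoxy)phenyl]-1-phenylhept-6-en-3-yl}oxy)dimethylsilane | COc1cc(OCOC)c([C@@H](/C=C/c2ccc(OCOC)cc2)C[C@@H](O[Si](C)(C)C(C)(C)C)CCc2ccccc2)c(OCOC)c1I | intermediate
26 | (2E)-N-methoxy-N-methyl-3-phenylprop-2-enamide | CON(C)C(=O)/C=C/c1ccccc1 | starting material
27 | (3-{(1E,3R,5S)-5-[(tert-butyldimethylsilyl)oxy]-1-[4-(methoxymethoxy)phenyl]-7-phenylhept-1-en-3-yl}-6-methoxy-2,4-bis(methoxymethoxy)phenyl)lithium | COc1cc(OCOC)c([C@@H](/C=C/c2ccc(OCOC)cc2)C[C@@H](O[Si](C)(C)C(C)(C)C)CCc2ccccc2)c(OCOC)c1[Li] | intermediate (not isolated)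
28 | lithium (2E)-1-(aryl)-1-[methoxy(methyl)amino]-3-phenylprop-2-en-1-olate, aryl as in 27, both epimers at the new carbinol carbon | COc1cc(OCOC)c([C@@H](/C=C/c2ccc(OCOC)cc2)C[C@@H](O[Si](C)(C)C(C)(C)C)CCc2ccccc2)c(OCOC)c1C(O[Li])(N(C)OC)/C=C/c1ccccc1 | intermediate (not isolated)
29 | (2E)-1-(3-{(1E,3R,5S)-5-[(tert-butyldimethylsilyl)oxy]-1-[4-(methoxymethoxy)phenyl]-7-phenylhept-1-en-3-yl}-6-methoxy-2,4-bis(methoxymethoxy)phenyl)-3-phenylprop-2-en-1-one | COc1cc(OCOC)c([C@@H](/C=C/c2ccc(OCOC)cc2)C[C@@H](O[Si](C)(C)C(C)(C)C)CCc2ccccc2)c(OCOC)c1C(=O)/C=C/c1ccccc1 | intermediate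
30 | alpinnanin C, (2E)-1-{2,4-dihydroxy-3-[(1E,3R,5S)-5-hydroxy-1-(4-hydroxyphenyl)-7-phenylhept-1-en-3-yl]-6-methoxyphenyl}-3-phenylprop-2-en-1-one | COc1cc(O)c([C@@H](/C=C/c2ccc(O)cc2)C[C@@H](O)CCc2ccccc2)c(O)c1C(=O)/C=C/c1ccccc1 | target

## Step count and least certain steps

Total: 12 steps. Longest linear sequence: 10 steps (1, 2, 3, 5, 6, 8, 9, 10, 11, 12); steps 4 and 7 prepare the side components 15 and 22.

**Step 3 (key step).**
- Risk: borate formation at a boron flanked by two ortho substituents may be slow. The benzylic chloride may lose its configuration by ionisation (assisted by the trioxygenated ring) or by chloride exchange before the second shift. Part of the Grignard reagent is consumed by ZnCl2.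
- Fallback (from 2, back at 20): the C3 carbenoid is changed from dichloromethane to a chiral lithiated carbamate. Arene 2 is lithiated as in step 2 and quenched with 2-isopropoxy-4,4,5,5-tetramethyl-1,3,2-dioxaborolane to give the pinacol boronate F1. 3,3-Diethoxypropan-1-ol is carbamoylated with N,N-diisopropylcarbamoyl chloride to give the carbamate F2. F2 is lithiated with s-BuLi/(+)-sparteine in Et2O at −78 °C, and the configurationally stable carbenoid is trapped by F1 with retention. On warming with MgBr2·OEt2 the aryl group migrates with inversion to give the secondary boronate F3, which has the same spatial arrangement at C3 as 13. The olefination of step 5 with 16 converts F3 into the diethyl acetal F4, and mild hydrolysis of this acyclic acetal gives aldehyde 20.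

**Step 5.**
- Risk: the hindered secondary boronate may form the borate only slowly. PhSeCl or mCPBA may attack the electron-rich ring A or the product alkene. Incomplete syn elimination would erode the E geometry.
- Fallback (from 13, back at 19): vinylmagnesium bromide is added to 13, followed by I2 and NaOMe (classical Zweifel olefination, retention at C3), to give the terminal alkene F5. Aldehyde 14 is methylenated with Ph3P=CH2 to the styrene F6. Cross-metathesis of F5 with excess F6 (second-generation Grubbs catalyst, RuCl2(=CHPh)(H2IMes)(PCy3), CH2Cl2, 40 °C) gives the E alkene 19.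

**Step 6.**
- Risk: hydrolysis of the dioxolane may not be separable from loss of the methoxymethyl groups on the very electron-rich ring A.
- Fallback (from 6, back at 20): C5 is carried at the ester oxidation level, so no acid is needed. The homologation of step 3 is run as far as chloride 11, and the lithium enolate of tert-butyl acetate (made with LiN(i-Pr)2) is used in place of 8 to give the β-boryl ester F7. Olefination with 16 as in step 5 gives the unsaturated ester F8. i-Bu2AlH reduces F8 to the primary alcohol F9, and Dess–Martin periodinane oxidises F9 to aldehyde 20.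

**Step 8.**
- Risk: facial selectivity may be poor with an α-unbranched aldehyde that carries several Lewis-basic ethers, and alkyl transfer from the functionalised dialkylzinc may be sluggish.
- Fallback (from 20, back at 23): (2-phenylethyl)magnesium bromide is added to 20 without facial control, giving 23 together with its C5 epimer, the alcohol F10. The diastereomers are separated by chromatography. F10 is inverted by a Mitsunobu reaction (4-nitrobenzoic acid, PPh3, diisopropyl azodicarboxylate) to the 4-nitrobenzoate F11, which K2CO3/MeOH cleaves to 23.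

**Step 12.**
- Risk: protic acid may protonate the 4-oxygenated styrene, with ring closure by a ring-A hydroxyl or the C5 hydroxyl, or addition of methanol. The chalcone may close to a flavanone. Cleavage of the methoxymethyl groups may stop short.
- Fallback (from 29, back at 30): TMSOTf/2,2'-bipyridyl in CH2Cl2 at 0 °C exchanges the three aryl methoxymethyl groups for trimethylsilyl groups without free protic acid, giving the tris(trimethylsilyl) ether F12. HF·pyridine buffered with pyridine in THF then removes all four silyl groups to give 30.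

## Further compounds

F1 | step 3 | 2-[4-methoxy-2,6-bis(methoxymethoxy)phenyl]-4,4,5,5-tetramethyl-1,3,2-dioxaborolane | COc1cc(OCOC)c(B2OC(C)(C)C(C)(C)O2)c(OCOC)c1
F2 | step 3 | 3,3-diethoxypropyl N,N-diisopropylcarbamate | CCOC(CCOC(=O)N(C(C)C)C(C)C)OCC
F3 | step 3 | 2-{(1S)-3,3-diethoxy-1-[4-methoxy-2,6-bis(methoxymethoxy)phenyl]propyl}-4,4,5,5-tetramethyl-1,3,2-dioxaborolane | COc1cc(OCOC)c([C@@H](B2OC(C)(C)C(C)(C)O2)CC(OCC)OCC)c(OCOC)c1
F4 | step 3 | 2-{(1E,3R)-5,5-diethoxy-1-[4-(methoxymethoxy)phenyl]pent-1-en-3-yl}-5-methoxy-1,3-bis(methoxymethoxy)benzene | COc1cc(OCOC)c([C@@H](/C=C/c2ccc(OCOC)cc2)CC(OCC)OCC)c(OCOC)c1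
F5 | step 5 | 2-{(2R)-2-[4-methoxy-2,6-bis(methoxymethoxy)phenyl]but-3-en-1-yl}-1,3-dioxolane | COc1cc(OCOC)c([C@@H](C=C)CC2OCCO2)c(OCOC)c1
F6 | step 5 | 1-ethenyl-4-(methoxymethoxy)benzene | C=Cc1ccc(OCOC)cc1
F7 | step 6 | tert-butyl (3S)-3-[(4R,5R)-4,5-dicyclohexyl-1,3,2-dioxaborolan-2-yl]-3-[4-methoxy-2,6-bis(methoxymethoxy)phenyl]propanoate | COc1cc(OCOC)c([C@@H](B2O[C@H](C3CCCCC3)[C@@H](C3CCCCC3)O2)CC(=O)OC(C)(C)C)c(OCOC)c1
F8 | step 6 | tert-butyl (3R,4E)-3-[4-methoxy-2,6-bis(methoxymethoxy)phenyl]-5-[4-(methoxymethoxy)phenyl]pent-4-enoate | COc1cc(OCOC)c([C@@H](/C=C/c2ccc(OCOC)cc2)CC(=O)OC(C)(C)C)c(OCOC)c1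
F9 | step 6 | (3R,4E)-3-[4-methoxy-2,6-bis(methoxymethoxy)phenyl]-5-[4-(methoxymethoxy)phenyl]pent-4-en-1-ol | COc1cc(OCOC)c([C@@H](/C=C/c2ccc(OCOC)cc2)CCO)c(OCOC)c1
F10 | step 8 | (3R,5R,6E)-5-[4-methoxy-2,6-bis(methoxymethoxy)phenyl]-7-[4-(methoxymethoxy)phenyl]-1-phenylhept-6-en-3-ol | COc1cc(OCOC)c([C@@H](/C=C/c2ccc(OCOC)cc2)C[C@H](O)CCc2ccccc2)c(OCOC)c1
F11 | step 8 | (3S,5R,6E)-5-[4-methoxy-2,6-bis(methoxymethoxy)phenyl]-7-[4-(methoxymethoxy)phenyl]-1-phenylhept-6-en-3-yl 4-nitrobenzoate | COc1cc(OCOC)c([C@@H](/C=C/c2ccc(OCOC)cc2)C[C@@H](OC(=O)c2ccc(cc2)[N+](=O)[O-])CCc2ccccc2)c(OCOC)c1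
F12 | step 12 | (2E)-1-(3-{(1E,3R,5S)-5-[(tert-butyldimethylsilyl)oxy]-7-phenyl-1-[4-(trimethylsilyloxy)phenyl]hept-1-en-3-yl}-6-methoxy-2,4-bis(trimethylsilyloxy)phenyl)-3-phenylprop-2-en-1-one | COc1cc(O[Si](C)(C)C)c([C@@H](/C=C/c2ccc(O[Si](C)(C)C)cc2)C[C@@H](O[Si](C)(C)C(C)(C)C)CCc2ccccc2)c(O[Si](C)(C)C)c1C(=O)/C=C/c1ccccc1
A1 | alternative 1 | 2-{(3S)-3-[(tert-butyldimethylsilyl)oxy]-1-hydroxy-5-phenylpentyl}-5-methoxybenzene-1,3-diol | COc1cc(O)c(C(O)C[C@@H](O[Si](C)(C)C(C)(C)C)CCc2ccccc2)c(O)c1
A2 | alternative 1 | tert-butyl(4-ethenylphenoxy)dimethylsilane | C=Cc1ccc(O[Si](C)(C)C(C)(C)C)cc1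
A3 | alternative 1 | 2,4-cis flavan: 4-{(2S)-2-[(tert-butyldimethylsilyl)oxy]-4-phenylbutyl}-2-{4-[(tert-butyldimethylsilyl)oxy]phenyl}-7-methoxychroman-5-ol | COc1cc(O)c2c(c1)O[C@@H](c1ccc(O[Si](C)(C)C(C)(C)C)cc1)C[C@H]2C[C@@H](O[Si](C)(C)C(C)(C)C)CCc1ccccc1
A4 | alternative 2 | 3-{(1E,3R,5S)-5-[(tert-butyldimethylsilyl)oxy]-1-[4-(methoxymethoxy)phenyl]-7-phenylhept-1-en-3-yl}-4-hydroxy-6-[(3E)-2-oxo-4-phenylbut-3-en-1-yl]-2H-pyran-2-one | O=C(/C=C/c1ccccc1)Cc1cc(O)c([C@@H](/C=C/c2ccc(OCOC)cc2)C[C@@H](O[Si](C)(C)C(C)(C)C)CCc2ccccc2)c(=O)o1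
A5 | alternative 2 | (2E)-1-(3-{(1E,3R,5S)-5-[(tert-butyldimethylsilyl)oxy]-1-[4-(methoxymethoxy)phenyl]-7-phenylhept-1-en-3-yl}-2,4,6-trihydroxyphenyl)-3-phenylprop-2-en-1-one | O=C(/C=C/c1ccccc1)c1c(O)cc(O)c([C@@H](/C=C/c2ccc(OCOC)cc2)C[C@@H](O[Si](C)(C)C(C)(C)C)CCc2ccccc2)c1O
A6 | alternative 3 | (3S)-5-[2,6-bis(benzyloxy)-4-methoxyphenyl]-1-phenylhex-5-en-3-ol | C=C(c1c(OCc2ccccc2)cc(OC)cc1OCc1ccccc1)C[C@@H](O)CCc1ccccc1
A7 | alternative 3 | 4-formylphenyl 2,2-dimethylpropanoate | CC(C)(C)C(=O)Oc1ccc(C=O)cc1
A8 | alternative 3 | all-cis 4-{4-[2,6-bis(benzyloxy)-4-methoxyphenyl]-6-(2-phenylethyl)tetrahydro-2H-pyran-2-yl}phenyl 2,2-dimethylpropanoate | O1[C@H](c2ccc(OC(=O)C(C)(C)C)cc2)C[C@H](c2c(OCc3ccccc3)cc(OC)cc2OCc2ccccc2)C[C@@H]1CCc1ccccc1
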